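**Plan**

1. Lactone atoms are called O1, C2 (C=O), C3 (=CH2), C4 (CO2H) and C5 (chain). Retrosynthetic cuts, in order: C3=CH2 (α-methylenation); O1–C5 (ring switch); C4–C5 together with the acyl–oxygen bond of a β-lactone (ketene–aldehyde [2+2]); one CH2–CH2 bond of the chain.
2. Enabling feature: C2 and the CO2H on C4 are the two ends of a succinic acid unit, and both can reach C5. The C4 carboxyl can therefore hold the C5 oxygen in an oxetan-2-one (C4, its carboxyl carbon, O, C5), a strained isomer of the target's oxolan-2-one ring (O1, C2, C3, C4, C5).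
3. Forward: chain aldehyde by copper-catalysed sp3–sp3 coupling and oxidation; the four-membered ring first, by catalytic asymmetric cycloaddition; then the five-membered ring from it by intramolecular SN2 attack of the C2 carboxylate at C5, which also sets the CO2H free; then the methylene; last the ketone.
4. Stereochemistry: C4 and C5 are set together, cis, by the cinchona alkaloid catalyst of the cycloaddition. C5 is then inverted stereospecifically in the ring switch and C4 is never enolised, so the cis-(3S,4R) β-lactone maps onto the cis-(4S,5S) lactone of the target.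

Key step: step 6

Assumption: O-trimethylsilylquinidine is taken to deliver the (3S,4R) β-lactone series in step 4; should the sense be the opposite, the pseudo-enantiomeric O-trimethylsilylquinine replaces it.

**Route**

Step 1
Reactants: 1 2-(2-bromoethyl)-2-methyl-1,3-dioxolane; 2 12-bromododecan-1-ol
Product: 4 14-(2-methyl-1,3-dioxolan-2-yl)tetradecan-1-ol, via Grignard reagent 3 (not isolated)
Conditions: 1, Mg, THF, 25 °C; then 2 (3 used at 2.2 equiv relative to 2), Li2CuCl4 (3 mol%), THF, −20 → 0 °C; aq. NH4Cl
Reagents that add atoms: none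
Why: Kochi-type copper-catalysed cross-coupling of a primary alkyl Grignard reagent with a primary alkyl bromide should join the two chain pieces, the first equivalent of 3 being spent as base on the hydroxyl group and the dioxolane being inert to the organometallic.

Step 2
Reactants: 4 14-(2-methyl-1,3-dioxolan-2-yl)tetradecan-1-ol
Product: 5 14-(2-methyl-1,3-dioxolan-2-yl)tetradecanal
Conditions: TEMPO (10 mol%), PhI(OAc)2 (1.1 equiv), CH2Cl2, 23 °C
Reagents that add atoms: none
Why: Oxoammonium (TEMPO) oxidation of a primary alcohol should stop at the aldehyde, and the dioxolane should tolerate the acetic acid released in anhydrous CH2Cl2.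

Step 3
Reactants: 6 4-(benzyloxy)-4-oxobutanoic acid (monobenzyl succinate)
Product: 7 benzyl 4-chloro-4-oxobutanoate
Conditions: (COCl)2 (1.2 equiv), DMF (cat.), CH2Cl2, 0 → 23 °C; concentrate
Reagents that add atoms: oxalyl chloride, ClC(=O)C(=O)Cl
Why: Standard acid chloride formation through the Vilsmeier-type chloroiminium catalyst, which leaves the benzyl ester untouched.

Step 4
Reactants: 5 14-(2-methyl-1,3-dioxolan-2-yl)tetradecanal; 7 benzyl 4-chloro-4-oxobutanoate
Product: 9 benzyl 2-[(3S,4R)-4-[13-(2-methyl-1,3-dioxolan-2-yl)tridecyl]-2-oxooxetan-3-yl]acetate (cis), via ketene 8 (not isolated)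
Conditions: O-trimethylsilylquinidine (10 mol%), LiClO4 (2 equiv), iPr2NEt (2.5 equiv), CH2Cl2/Et2O, −78 °C; 7 (2 equiv) added slowly
Reagents that add atoms: none
Why: Acyl halide–aldehyde cyclocondensation (Wynberg-type formal [2+2] of a ketene with an aldehyde): the alkaloid adds to ketene 8 to give a (Z)-ammonium enolate, which adds to the lithium-activated aldehyde through a closed chair-like transition state and lactonises with release of the catalyst, so that the catalyst sets the absolute configuration of both new centres and the closed transition state their cis relationship.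

Step 5
Reactants: 9 benzyl 2-[(3S,4R)-4-[13-(2-methyl-1,3-dioxolan-2-yl)tridecyl]-2-oxooxetan-3-yl]acetate
Product: 10 2-[(3S,4R)-4-[13-(2-methyl-1,3-dioxolan-2-yl)tridecyl]-2-oxooxetan-3-yl]acetic acid
Conditions: H2 (1 atm), Pd/C (10%), EtOAc, 23 °C; filter, concentrate below 25 °C
Reagents that add atoms: none
Why: Hydrogenolysis of a benzyl ester under neutral conditions should spare the non-benzylic β-lactone and the dioxolane, and the un-ionised acid is a poor nucleophile in ethyl acetate, so 10 should be isolable (an early ring switch here would only anticipate step 6).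

Step 6
Reactants: 10 2-[(3S,4R)-4-[13-(2-methyl-1,3-dioxolan-2-yl)tridecyl]-2-oxooxetan-3-yl]acetic acid
Product: 11 (2S,3S)-2-[13-(2-methyl-1,3-dioxolan-2-yl)tridecyl]-5-oxooxolane-3-carboxylic acid (cis)
Conditions: iPr2NEt (0.1 equiv), MeCN (0.02 M), 23 → 40 °C; aq. NaH2PO4
Reagents that add atoms: none
Why: Proposed new method: the base turns the side-chain acid into its carboxylate, which attacks the oxygen-bearing ring carbon of the oxetan-2-one from the side opposite the ring oxygen in an intramolecular SN2 displacement with alkyl–oxygen scission, so that the strained β-lactone opens as the γ-lactone closes and the former lactone carbonyl leaves as a carboxylate, which takes a proton from the next molecule of 10 and makes the base catalytic. The closest known reaction types are the opening of β-lactones by carboxylate salts at the alkyl carbon with inversion (the propagation step of their anionic ring-opening polymerisation, and the same site at which azide and thiolates open cis-3,4-dialkyl β-lactones) and the isomerisation of oxetane carboxylic acids to γ-lactones. The oxolan-2-one ring closes in the 5-exo-tet mode. No stereocentre is created: the carbinol centre is inverted stereospecifically (4R in 10 becomes 2S in 11) and the neighbouring centre is untouched, so the cis-β-lactone can only give the cis-γ-lactone. The step needs attack at the alkyl carbon instead of the lactone carbonyl (the latter would pass through a cyclic anhydride, return the oxygen with retention and lead into the trans series) and no enolisation; a weakly basic carboxylate in a dipolar aprotic solvent without Lewis acid favours the SN2 path, the amine is too weak to deprotonate the lactone α-carbon, and high dilution suppresses intermolecular opening.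

Step 7
Reactants: 11 (2S,3S)-2-[13-(2-methyl-1,3-dioxolan-2-yl)tridecyl]-5-oxooxolane-3-carboxylic acid
Product: 13 (2S,3S)-4-methylidene-2-[13-(2-methyl-1,3-dioxolan-2-yl)tridecyl]-5-oxooxolane-3-carboxylic acid, via dicarboxylic acid 12 (not isolated)
Conditions: MeOMgOCO2Me (Stiles' reagent, 2 M in DMF, excess), 135 °C; cold 1 M HCl, extraction (crude 12); then 37% aq. HCHO, PhNHMe, NaOAc, AcOH, 23 °C
Reagents that add atoms: formaldehyde, C=O (the methylene carbon); methoxymagnesium methyl carbonate, COC(=O)O[Mg]OC (its CO2 unit is held only in 12 and is lost again)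
Why: Stiles carboxylation followed by decarboxylative Mannich methylenation, the standard α-methylenation of paraconic acids: only the lactone α-CH2 is carboxylated (magnesium chelate), and the malonic half-acid 12 condenses with the iminium ion from HCHO and PhNHMe and loses CO2 and the amine to give the exocyclic alkene, while the carboxyl-bearing centre (α to a carboxylate, not enolised) and the carbinol centre are untouched and the dioxolane keeps the ketone out of the carboxylation.

Step 8
Reactants: 13 (2S,3S)-4-methylidene-2-[13-(2-methyl-1,3-dioxolan-2-yl)tridecyl]-5-oxooxolane-3-carboxylic acid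
Product: 14 allo-pertusaric acid, (2S,3S)-4-methylidene-5-oxo-2-(14-oxopentadecyl)oxolane-3-carboxylic acid
Conditions: 1 M aq. HCl, THF, 23 °C
Reagents that add atoms: water, O
Why: Acid-catalysed hydrolysis of the dioxolane should free the methyl ketone, the α-methylene lactone, the free acid and the cis relationship being stable to dilute aqueous acid at 23 °C because epimerisation and migration of the double bond into the ring need base.

**Compound list**

1 | 2-(2-bromoethyl)-2-methyl-1,3-dioxolane | CC1(CCBr)OCCO1 | starting material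
2 | 12-bromododecan-1-ol | OCCCCCCCCCCCCBr | starting material
3 | [2-(2-methyl-1,3-dioxolan-2-yl)ethyl]magnesium bromide | CC1(CC[Mg]Br)OCCO1 | intermediate
4 | 14-(2-methyl-1,3-dioxolan-2-yl)tetradecan-1-ol | OCCCCCCCCCCCCCCC1(C)OCCO1 | intermediate
5 | 14-(2-methyl-1,3-dioxolan-2-yl)tetradecanal | O=CCCCCCCCCCCCCCC1(C)OCCO1 | intermediate
6 | 4-(benzyloxy)-4-oxobutanoic acid | OC(=O)CCC(=O)OCc1ccccc1 | starting material
7 | benzyl 4-chloro-4-oxobutanoate | ClC(=O)CCC(=O)OCc1ccccc1 | intermediate
8 | benzyl 4-oxobut-3-enoate (ketene) | O=C=CCC(=O)OCc1ccccc1 | intermediate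
9 | benzyl 2-[(3S,4R)-4-[13-(2-methyl-1,3-dioxolan-2-yl)tridecyl]-2-oxooxetan-3-yl]acetate | O=C(C[C@@H]1C(=O)O[C@@H]1CCCCCCCCCCCCCC2(C)OCCO2)OCc3ccccc3 | intermediate
10 | 2-[(3S,4R)-4-[13-(2-methyl-1,3-dioxolan-2-yl)tridecyl]-2-oxooxetan-3-yl]acetic acid | OC(=O)C[C@@H]1C(=O)O[C@@H]1CCCCCCCCCCCCCC2(C)OCCO2 | intermediate
11 | (2S,3S)-2-[13-(2-methyl-1,3-dioxolan-2-yl)tridecyl]-5-oxooxolane-3-carboxylic acid | O=C1C[C@H](C(=O)O)[C@H](CCCCCCCCCCCCCC2(C)OCCO2)O1 | intermediate
12 | (2S,3S)-2-[13-(2-methyl-1,3-dioxolan-2-yl)tridecyl]-5-oxooxolane-3,4-dicarboxylic acid (either configuration at C4) | OC(=O)C1C(=O)O[C@@H](CCCCCCCCCCCCCC2(C)OCCO2)[C@H]1C(=O)O | intermediate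
13 | (2S,3S)-4-methylidene-2-[13-(2-methyl-1,3-dioxolan-2-yl)tridecyl]-5-oxooxolane-3-carboxylic acid | C=C1C(=O)O[C@@H](CCCCCCCCCCCCCC2(C)OCCO2)[C@H]1C(=O)O | intermediate
14 | allo-pertusaric acid, (2S,3S)-4-methylidene-5-oxo-2-(14-oxopentadecyl)oxolane-3-carboxylic acid | C=C1C(=O)O[C@@H](CCCCCCCCCCCCCC(C)=O)[C@H]1C(=O)O | target

**Summary**

Total step count: 8. Longest linear sequence: 7 steps (steps 1, 2, 4, 5, 6, 7, 8).

Steps most likely to fail:

1. Step 6 (ring switch). The carboxylate may attack the lactone carbonyl instead of the carbinol carbon; this acyl–oxygen scission through a cyclic anhydride would return the oxygen with retention and lead into the trans series. Intermolecular opening to oligomers is the second risk. The fallback sets out from 9 and comes back at 11, and it separates the two events. With the side-chain carboxyl still blocked as its benzyl ester, 9 is opened by an external carboxylate, CsOAc in DMF at 40–50 °C (alkyl–oxygen opening of a β-lactone by a carboxylate salt, inversion), to give (2S,3S)-3-acetoxy-2-[2-(benzyloxy)-2-oxoethyl]-16-(2-methyl-1,3-dioxolan-2-yl)hexadecanoic acid F1. K2CO3 in MeOH at 23 °C then removes the acetate, the freed alkoxide acylates onto the side-chain ester (5-exo-trig, retention at the carbinol carbon), and acidification to pH 3 closes any ring-opened hydroxy ester and gives 11. In F1 no β-lactone is left, so the anhydride pathway does not exist.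

2. Step 4 (cycloaddition). The ester-bearing ketene may dimerise faster than it adds to the unbranched aldehyde, or the cis and facial selectivity may be poor. The fallback sets out from 5 and comes back at 10, and it builds the same cis-β-lactone by auxiliary-controlled aldol chemistry. (S)-4-Benzyl-1,3-oxazolidin-2-one is acylated with pent-4-enoyl chloride (n-BuLi, THF, −78 °C) to (4S)-4-benzyl-3-(pent-4-enoyl)-1,3-oxazolidin-2-one F2. Its dibutylboron (Z)-enolate (Bu2BOTf, iPr2NEt, CH2Cl2, −78 → 0 °C) adds to 5 to give the Evans syn-aldol adduct (4S)-4-benzyl-3-[(2S,3R)-3-hydroxy-16-(2-methyl-1,3-dioxolan-2-yl)-2-(prop-2-en-1-yl)hexadecanoyl]-1,3-oxazolidin-2-one F3. LiOH/H2O2 (THF/H2O, 0 °C) removes the auxiliary to give (2S,3R)-3-hydroxy-16-(2-methyl-1,3-dioxolan-2-yl)-2-(prop-2-en-1-yl)hexadecanoic acid F4. Carboxyl activation with PhSO2Cl in pyridine at 0 °C closes, with retention, (3S,4R)-4-[13-(2-methyl-1,3-dioxolan-2-yl)tridecyl]-3-(prop-2-en-1-yl)oxetan-2-one F5. Ozonolysis (O3, CH2Cl2, −78 °C; PPh3) gives 2-[(3S,4R)-4-[13-(2-methyl-1,3-dioxolan-2-yl)tridecyl]-2-oxooxetan-3-yl]acetaldehyde F6, and Pinnick oxidation (NaClO2, NaH2PO4, 2-methylbut-2-ene, t-BuOH/H2O) gives 10. The allyl group is used as the masked carboxyl because an ester side chain would lactonise onto the aldol hydroxyl with retention.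

3. Step 7 (methylenation). The long heating with the magnesium reagent may cause epimerisation at the carboxyl-bearing carbon or migration of the new double bond into the ring, and partial loss of the dioxolane would open the way to methylenation next to the ketone. The fallback sets out from 11 and comes back at 13, and it works at low temperature through the dianion. LiN(SiMe3)2 (2.2 equiv, THF, −78 °C) forms the carboxylate–lactone enolate, which is trapped with Eschenmoser's salt (CH2=NMe2 iodide) to give (2S,3S)-4-[(dimethylamino)methyl]-2-[13-(2-methyl-1,3-dioxolan-2-yl)tridecyl]-5-oxooxolane-3-carboxylic acid F7. Quaternisation with MeI in MeOH and elimination with aq. NaHCO3 give 13.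

**Further compounds**

F1 | step 6 | (2S,3S)-3-acetoxy-2-[2-(benzyloxy)-2-oxoethyl]-16-(2-methyl-1,3-dioxolan-2-yl)hexadecanoic acid | O=C(C[C@H](C(=O)O)[C@@H](OC(C)=O)CCCCCCCCCCCCCC1(C)OCCO1)OCc2ccccc2
F2 | step 4 | (4S)-4-benzyl-3-(pent-4-enoyl)-1,3-oxazolidin-2-one | C=CCCC(=O)N1[C@@H](Cc2ccccc2)COC1=O
F3 | step 4 | (4S)-4-benzyl-3-[(2S,3R)-3-hydroxy-16-(2-methyl-1,3-dioxolan-2-yl)-2-(prop-2-en-1-yl)hexadecanoyl]-1,3-oxazolidin-2-one | C=CC[C@H](C(=O)N1[C@@H](Cc2ccccc2)COC1=O)[C@H](O)CCCCCCCCCCCCCC3(C)OCCO3
F4 | step 4 | (2S,3R)-3-hydroxy-16-(2-methyl-1,3-dioxolan-2-yl)-2-(prop-2-en-1-yl)hexadecanoic acid | C=CC[C@H](C(=O)O)[C@H](O)CCCCCCCCCCCCCC1(C)OCCO1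
F5 | step 4 | (3S,4R)-4-[13-(2-methyl-1,3-dioxolan-2-yl)tridecyl]-3-(prop-2-en-1-yl)oxetan-2-one | C=CC[C@@H]1C(=O)O[C@@H]1CCCCCCCCCCCCCC2(C)OCCO2
F6 | step 4 | 2-[(3S,4R)-4-[13-(2-methyl-1,3-dioxolan-2-yl)tridecyl]-2-oxooxetan-3-yl]acetaldehyde | O=CC[C@@H]1C(=O)O[C@@H]1CCCCCCCCCCCCCC2(C)OCCO2
F7 | step 7 | (2S,3S)-4-[(dimethylamino)methyl]-2-[13-(2-methyl-1,3-dioxolan-2-yl)tridecyl]-5-oxooxolane-3-carboxylic acid | CN(C)CC1C(=O)O[C@@H](CCCCCCCCCCCCCC2(C)OCCO2)[C@H]1C(=O)O
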